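**Retrosynthetic overview**
1. C6–C7 bond: rhodium-catalysed 1,4-addition of an (E)-alkenylboron side chain to a 5-methylidene-cyclopentenone. Kinetic protonation of the resulting enolate sets C8.
2. The exocyclic CH2 (C7) comes from formaldehyde. The C10=C11 enone comes from a regiodefined enol silane.
3. Key step: the five-membered ring arises by a desymmetrising one-carbon ring expansion (1,2-alkyl shift) of a prochiral 3-acetoxy-3-octenylcyclobutanone with TMSCHN2. This sets C12.
4. The cyclobutanone comes from 3-silyloxycyclobutanone and a (Z)-oct-2-enylcerium reagent made from oct-1-ene. The side chain comes from methyl 4-oxobutanoate, an ethynyl Grignard reagent and a lipase resolution (sets C4).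
5. Ring order: the only carbocycle is bought as a four-membered ring and enlarged once to the five-membered ring. No other ring is made.

Assumption: prostanoid numbering is used for positions (C1 is the ester carbon; C8 and C12 are the ring carbons that carry the two chains), and compounds 1, 2 and 13 are catalogue items.

**Step 1**
Reactants: 1 oct-1-ene; 2 3-[(tert-butyldimethylsilyl)oxy]cyclobutan-1-one
Product: 6 3-[(tert-butyldimethylsilyl)oxy]-1-[(2Z)-oct-2-en-1-yl]cyclobutyl acetate (cis/trans mixture), via (Z)-oct-2-enylpotassium 3 (not isolated), via (Z)-oct-2-enylcerium dichloride 4 (not isolated), via cerium cyclobutanolate 5 (not isolated)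
Conditions: n-BuLi, KOt-Bu, THF, −50 °C, 3 h; CeCl3, −78 °C; 2, −78 °C; Ac2O, DMAP, −78 °C to rt
Reagents that add atoms: acetic anhydride CC(=O)OC(C)=O
Why: Schlosser-base allylic metalation gives the allylpotassium, which settles in its endo (Z) form, and the derived allylcerium adds to the strained ketone through its unsubstituted terminus with the Z geometry kept (organocerium 1,2-addition, then O-acylation of the alkoxide); the cis/trans ratio does not matter because step 3 removes that element.

**Step 2**
Reactants: 6 3-[(tert-butyldimethylsilyl)oxy]-1-[(2Z)-oct-2-en-1-yl]cyclobutyl acetate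
Product: 7 3-hydroxy-1-[(2Z)-oct-2-en-1-yl]cyclobutyl acetate (cis/trans mixture)
Conditions: HF·pyridine, THF, 0 °C to rt
Reagents that add atoms: none
Why: Fluoride-driven desilylation under mildly acidic conditions frees the secondary alcohol without touching the tertiary acetate or the Z-alkene and without base-induced acyl migration.

**Step 3**
Reactants: 7 3-hydroxy-1-[(2Z)-oct-2-en-1-yl]cyclobutyl acetate
Product: 8 1-[(2Z)-oct-2-en-1-yl]-3-oxocyclobutyl acetate (achiral, prochiral)
Conditions: Dess–Martin periodinane, CH2Cl2, rt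
Reagents that add atoms: none
Why: Dess–Martin oxidation is neutral enough to leave the β-acetoxy ketone intact, and both diastereomers of 7 converge on one mirror-symmetric ketone.

**Step 4**
Reactants: 8 1-[(2Z)-oct-2-en-1-yl]-3-oxocyclobutyl acetate
Product: 11 (1S)-1-[(2Z)-oct-2-en-1-yl]-4-oxocyclopent-2-en-1-yl acetate, via α-silyl ketone 9 (not isolated), via enol silane 10 (not isolated)
Conditions: Sc(OTf)3 (10 mol %), chiral N,N'-dioxide ligand (pipecolic acid 2,6-diisopropylanilide arms, C3 linker, 11 mol %), TMSCHN2 (1.2 equiv), toluene, −40 °C; solvent swap to MeCN, Pd(OAc)2 (1.05 equiv), rt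
Reagents that add atoms: (trimethylsilyl)diazomethane C[Si](C)(C)C=[N+]=[N-]
Why: Proposed new method: a chiral scandium triflate/N,N'-dioxide Lewis acid binds the prochiral ketone, steers one prochiral face of the diazo carbon onto the carbonyl and thereby fixes the rotamer of the β-oxido diazonium ion in which only one of the two enantiotopic ring CH2 groups lies anti-periplanar to N2, so that the strain-driven 1,2-alkyl shift (about 20 kcal/mol released) enlarges the four-membered ring and sets C12 (the ligand antipode is chosen to give the drawn sense), after which a 1,3-Brook shift gives the regiodefined enol silane and Saegusa–Ito dehydrosilylation places the C10=C11 bond; the closest known reactions are the racemic Sc(OTf)3-catalysed trimethylsilyldiazomethane homologation of cyclobutanones (Tiffeneau–Demjanov type), chiral-scandium diazoalkane insertions that set α-centres, and enantiotopic-group-selective Baeyer–Villiger oxidation of 3-substituted cyclobutanones.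

**Step 5**
Reactants: 11 (1S)-1-[(2Z)-oct-2-en-1-yl]-4-oxocyclopent-2-en-1-yl acetate
Product: 12 (1R)-5-methylidene-1-[(2Z)-oct-2-en-1-yl]-4-oxocyclopent-2-en-1-yl acetate
Conditions: (CH2O)n, i-Pr2NH·CF3CO2H, CF3CO2H (10 mol %), THF, reflux
Reagents that add atoms: formaldehyde (as paraformaldehyde) C=O
Why: Direct α-methylenation (Mannich condensation followed by β-elimination of the amine) can only occur at C8, the sole enolisable position, and the weakly acidic medium avoids an enolate next to the acetate; C12 is untouched and only its descriptor changes.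

**Step 6**
Reactants: 13 methyl 4-oxobutanoate
Product: 14 methyl 4-hydroxyhex-5-ynoate (racemic)
Conditions: HC≡CMgBr, THF, −78 °C; cold aqueous NH4Cl
Reagents that add atoms: ethynylmagnesium bromide C#C[Mg]Br
Why: Grignard 1,2-addition is much faster at the aldehyde than at the ester at −78 °C, and a cold neutral quench keeps the γ-hydroxy ester from lactonising before the next step.

**Step 7**
Reactants: 14 methyl 4-hydroxyhex-5-ynoate (racemic)
Product: 15 methyl (4S)-4-acetoxyhex-5-ynoate
Conditions: Candida antarctica lipase B (immobilised), vinyl acetate, MTBE, rt, stopped near 45 % conversion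
Reagents that add atoms: vinyl acetate C=COC(C)=O
Why: Lipase-catalysed kinetic resolution by irreversible transesterification follows the Kazlauskas rule (small ethynyl group, large ester arm), so the (S)-alcohol is acylated and C4 is set together with its acetate.

**Step 8**
Reactants: 12 (1R)-5-methylidene-1-[(2Z)-oct-2-en-1-yl]-4-oxocyclopent-2-en-1-yl acetate; 15 methyl (4S)-4-acetoxyhex-5-ynoate
Product: 17 methyl (4S,5E)-4-acetoxy-7-{(1S,5R)-5-acetoxy-5-[(2Z)-oct-2-en-1-yl]-2-oxocyclopent-3-en-1-yl}hept-5-enoate, via alkenylboronate 16 (not isolated)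
Conditions: 15, pinacolborane, Cp2Zr(H)Cl (5 mol %), Et3N (10 mol %), 60 °C; then 12, [Rh(cod)(OH)]2 (2.5 mol %), KOH (20 mol %), dioxane/H2O 10:1, rt, short reaction time
Reagents that add atoms: none
Why: Syn-hydroboration fixes the E-alkene, the Hayashi–Miyaura-type rhodium-catalysed 1,4-addition attacks the unhindered exocyclic CH2 rather than C11 next to the quaternary centre, and kinetic protonation of the oxa-allyl rhodium/enol from the face carrying the small acetoxy group (opposite the octenyl arm) puts H8 cis to the acetate and so sets (S)-C8.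

**Compound list**
1 | oct-1-ene | C=CCCCCCC | starting material
2 | 3-[(tert-butyldimethylsilyl)oxy]cyclobutan-1-one | O=C1CC(O[Si](C)(C)C(C)(C)C)C1 | starting material
3 | (Z)-oct-2-enylpotassium | [K+].[CH2-]/C=C\CCCCC | intermediate
4 | (Z)-oct-2-enylcerium dichloride | Cl[Ce](Cl)C/C=C\CCCCC | intermediate
5 | dichlorocerium 3-[(tert-butyldimethylsilyl)oxy]-1-[(2Z)-oct-2-en-1-yl]cyclobutanolate | CCCCC/C=C\CC1(O[Ce](Cl)Cl)CC(O[Si](C)(C)C(C)(C)C)C1 | intermediate
6 | 3-[(tert-butyldimethylsilyl)oxy]-1-[(2Z)-oct-2-en-1-yl]cyclobutyl acetate (cis/trans mixture) | CCCCC/C=C\CC1(OC(C)=O)CC(O[Si](C)(C)C(C)(C)C)C1 | intermediate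
7 | 3-hydroxy-1-[(2Z)-oct-2-en-1-yl]cyclobutyl acetate (cis/trans mixture) | CCCCC/C=C\CC1(OC(C)=O)CC(O)C1 | intermediate
8 | 1-[(2Z)-oct-2-en-1-yl]-3-oxocyclobutyl acetate | CCCCC/C=C\CC1(OC(C)=O)CC(=O)C1 | intermediate
9 | (1S)-1-[(2Z)-oct-2-en-1-yl]-4-oxo-3-(trimethylsilyl)cyclopentyl acetate (silyl-bearing carbon undefined) | CCCCC/C=C\C[C@@]1(OC(C)=O)CC([Si](C)(C)C)C(=O)C1 | intermediate
10 | (1R)-1-[(2Z)-oct-2-en-1-yl]-3-[(trimethylsilyl)oxy]cyclopent-3-en-1-yl acetate | CCCCC/C=C\C[C@@]1(OC(C)=O)CC=C(O[Si](C)(C)C)C1 | intermediate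
11 | (1S)-1-[(2Z)-oct-2-en-1-yl]-4-oxocyclopent-2-en-1-yl acetate | CCCCC/C=C\C[C@@]1(OC(C)=O)C=CC(=O)C1 | intermediate
12 | (1R)-5-methylidene-1-[(2Z)-oct-2-en-1-yl]-4-oxocyclopent-2-en-1-yl acetate | CCCCC/C=C\C[C@@]1(OC(C)=O)C=CC(=O)C1=C | intermediate
13 | methyl 4-oxobutanoate | COC(=O)CCC=O | starting material
14 | methyl 4-hydroxyhex-5-ynoate (racemic) | C#CC(O)CCC(=O)OC | intermediate
15 | methyl (4S)-4-acetoxyhex-5-ynoate | C#C[C@H](CCC(=O)OC)OC(C)=O | intermediate
16 | methyl (4S,5E)-4-acetoxy-6-(4,4,5,5-tetramethyl-1,3,2-dioxaborolan-2-yl)hex-5-enoate | CC1(C)OB(/C=C/[C@H](CCC(=O)OC)OC(C)=O)OC1(C)C | intermediate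
17 | methyl (4S,5E)-4-acetoxy-7-{(1S,5R)-5-acetoxy-5-[(2Z)-oct-2-en-1-yl]-2-oxocyclopent-3-en-1-yl}hept-5-enoate | CCCCC/C=C\C[C@@]1(OC(C)=O)C=CC(=O)[C@H]1C/C=C/[C@H](CCC(=O)OC)OC(C)=O | target

**Total step count:** 8. **Longest linear sequence:** 6 (steps 1, 2, 3, 4, 5, 8).

**Steps most likely to fail**

Step 4 (the proposed new step) could fail because the catalyst distinguishes the two remote groups on C12 poorly, giving low enantiomeric excess, or because the acetate is lost under Lewis acid. The fallback uses known substrate-controlled chemistry, sets out from 4 and comes back to the route at 11. The organocerium 4 is added to commercial (R)-4-[(tert-butyldimethylsilyl)oxy]cyclopent-2-en-1-one, where 1,2-attack occurs anti to the silyloxy group. Quenching with acetic anhydride gives (1S,4R)-4-[(tert-butyldimethylsilyl)oxy]-1-[(2Z)-oct-2-en-1-yl]cyclopent-2-en-1-yl acetate F2. HF·pyridine then frees (1S,4R)-4-hydroxy-1-[(2Z)-oct-2-en-1-yl]cyclopent-2-en-1-yl acetate F3, and Dess–Martin oxidation of F3 gives 11.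

Step 1 could fail through attack at the substituted allyl terminus or through erosion of the Z geometry during the potassium-to-cerium exchange. The fallback sets out from 2 and comes back at 6. Allylmagnesium bromide is added to 2 and the alkoxide is quenched with acetic anhydride to give 1-allyl-3-[(tert-butyldimethylsilyl)oxy]cyclobutyl acetate F1. The Z-alkene is then built by Z-selective cross metathesis of F1 with hept-1-ene, using the cyclometalated ruthenium nitrato catalyst of Grubbs, which gives 6.

Step 8 could fail because substrate-controlled protonation is not selective enough, or because C8 epimerises to the more stable trans-dialkyl isomer in the aqueous medium. The fallback sets out from 12 (with 16) and comes back at 17. The addition is run as before and any methyl (4S,5E)-4-acetoxy-7-{(1R,5R)-5-acetoxy-5-[(2Z)-oct-2-en-1-yl]-2-oxocyclopent-3-en-1-yl}hept-5-enoate F4 is not separated. The epimer mixture is converted with TMSOTf/Et3N into the single methyl (4S,5E)-4-acetoxy-7-{(5R)-5-acetoxy-5-[(2Z)-oct-2-en-1-yl]-2-[(trimethylsilyl)oxy]cyclopenta-1,3-dien-1-yl}hept-5-enoate F5. F5 is then protonated at −78 °C under reagent control with the Lewis-acid-assisted Brønsted acid BINOL·SnCl4, its enantiomer chosen for (S)-C8, with 2,6-dimethylphenol as the stoichiometric proton source, to give 17.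

**Further compounds**
F1 | step 1 | 1-allyl-3-[(tert-butyldimethylsilyl)oxy]cyclobutyl acetate | C=CCC1(OC(C)=O)CC(O[Si](C)(C)C(C)(C)C)C1
F2 | step 4 | (1S,4R)-4-[(tert-butyldimethylsilyl)oxy]-1-[(2Z)-oct-2-en-1-yl]cyclopent-2-en-1-yl acetate | CCCCC/C=C\C[C@@]1(OC(C)=O)C=C[C@H](O[Si](C)(C)C(C)(C)C)C1
F3 | step 4 | (1S,4R)-4-hydroxy-1-[(2Z)-oct-2-en-1-yl]cyclopent-2-en-1-yl acetate | CCCCC/C=C\C[C@@]1(OC(C)=O)C=C[C@H](O)C1
F4 | step 8 | methyl (4S,5E)-4-acetoxy-7-{(1R,5R)-5-acetoxy-5-[(2Z)-oct-2-en-1-yl]-2-oxocyclopent-3-en-1-yl}hept-5-enoate | CCCCC/C=C\C[C@@]1(OC(C)=O)C=CC(=O)[C@@H]1C/C=C/[C@H](CCC(=O)OC)OC(C)=O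
F5 | step 8 | methyl (4S,5E)-4-acetoxy-7-{(5R)-5-acetoxy-5-[(2Z)-oct-2-en-1-yl]-2-[(trimethylsilyl)oxy]cyclopenta-1,3-dien-1-yl}hept-5-enoate | CCCCC/C=C\C[C@@]1(OC(C)=O)C=CC(O[Si](C)(C)C)=C1C/C=C/[C@H](CCC(=O)OC)OC(C)=O
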